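## Retrosynthetic overview

1. 31 ⇒ chemoselective diimide reduction of dienoic acid 30 ⇒ Wittig union of allylic phosphonium salt 19 (rings A and B) with α-peroxy aldehyde 27 (dioxane).
2. Dioxane: the C3–O bond comes from a 6-exo intramolecular peroxy-Michael addition of tertiary hydroperoxide 24 to its own (E)-2-methylenoate. The glycol left on C6 is the masked aldehyde.
3. 24 ⇒ invertive perhydrolysis of epoxy enoate 23 ⇒ cross-metathesis and Sharpless epoxidation of geraniol.
4. 19 ⇒ ring B by hydroboration and intramolecular B-alkyl Suzuki coupling of dienyl triflate 15. The Z-alkylidene comes from syn-vinylcupration of ynoate 10, and ring A is 2,2-dimethylcyclohexanone.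
5. Ring order: A (bought) → B (step 7); the dioxane (step 13) is made independently; the fragments are joined in step 16.

Target as read from the SMILES: (2S,3R,6S). The propanoate arm on C3 is cis to the 6-methyl group. The exocyclic alkene is Z, with the side chain on the side of the doubly allylic ring CH2.

## Fragment A (rings A and B)

Step 1
Reactants: 1 2,2-dimethylcyclohexanone; 2 3-bromo-1-(trimethylsilyl)prop-1-yne
Product: 4 2,2-dimethyl-6-[3-(trimethylsilyl)prop-2-yn-1-yl]cyclohexan-1-one (racemic), via lithium enolate 3 (not isolated)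
Conditions: LiN(iPr)2, THF, −78 °C; then 2, DMPU, −78 °C → rt
Reagents that add atoms: lithium diisopropylamide, [Li+].CC(C)[N-]C(C)C (its lithium stays only in 3)
Why: Kinetic enolate alkylation (SN2) works because the ketone can enolise only towards C6, the silyl cap masks the acidic alkyne C–H, and the new stereocentre is irrelevant since it becomes sp2 in step 2.

Step 2
Reactants: 4
Product: 6 6,6-dimethyl-2-[3-(trimethylsilyl)prop-2-yn-1-yl]cyclohex-1-en-1-yl trifluoromethanesulfonate, via potassium enolate 5 (not isolated)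
Conditions: KN(SiMe3)2, THF, −78 → 0 °C; then PhNTf2, 0 °C → rt
Reagents that add atoms: N-phenylbis(trifluoromethanesulfonimide), O=S(=O)(C(F)(F)F)N(c1ccccc1)S(=O)(=O)C(F)(F)F; potassium bis(trimethylsilyl)amide, [K+].C[Si](C)(C)[N-][Si](C)(C)C (its potassium stays only in 5)
Why: Enolate O-sulfonylation (vinyl triflate synthesis) can give only one enolate, so the tetrasubstituted C=C that becomes the ring-fusion alkene is fixed next to the CMe2 group and no stereocentre remains.

Step 3
Reactants: 6
Product: 7 6,6-dimethyl-2-(prop-2-yn-1-yl)cyclohex-1-en-1-yl trifluoromethanesulfonate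
Conditions: K2CO3 (cat.), MeOH, 0 °C → rt
Reagents that add atoms: none
Why: Methoxide-catalysed protodesilylation of the alkynylsilane is fast, while the hindered vinyl triflate survives catalytic carbonate in cold methanol.

Step 4
Reactants: 7; 8 methyl chloroformate
Product: 10 methyl 4-{3,3-dimethyl-2-[(trifluoromethylsulfonyl)oxy]cyclohex-1-en-1-yl}but-2-ynoate, via lithium acetylide 9 (not isolated)
Conditions: LiN(iPr)2, THF, −78 °C; then 8, −78 → −30 °C
Reagents that add atoms: lithium diisopropylamide, [Li+].CC(C)[N-]C(C)C (its lithium stays only in 9)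
Why: Acetylide C-acylation works because the sp C–H is by far the most acidic site, and the low temperature keeps the doubly activated CH2 from isomerising to the allenoate.

Step 5
Reactants: 10; 11 vinylmagnesium bromide
Product: 14 methyl (2E)-3-({3,3-dimethyl-2-[(trifluoromethylsulfonyl)oxy]cyclohex-1-en-1-yl}methyl)penta-2,4-dienoate, via vinylcopper 12 (not isolated), via alkenylcopper adduct 13 (not isolated)
Conditions: 11, CuI (1:1), THF, −40 °C; then 10, −78 °C; aq NH4Cl at −78 °C
Reagents that add atoms: CuI, [Cu+].[I-] (its copper stays only in 12 and 13)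
Why: In this syn-carbocupration of an alkynoate, vinyl and copper add to the same side and cold protonation retains configuration, so the ester ends cis to the ring-A CH2 and trans to the vinyl group (the alkene geometry of the target), while the hindered triflate is inert to organocopper at −78 °C.

Step 6
Reactants: 14
Product: 15 2-[(2E)-2-ethenyl-4-hydroxybut-2-en-1-yl]-6,6-dimethylcyclohex-1-en-1-yl trifluoromethanesulfonate
Conditions: iBu2AlH, CH2Cl2, −78 °C; aq KNaC4H4O6 work-up
Reagents that add atoms: none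
Why: This 1,2-reduction of the ester leaves the diene, its geometry and the triflate untouched, and it removes the acidity of the doubly allylic CH2 before the basic coupling.

Step 7
Reactants: 15
Product: 17 2-[(2Z)-5,5-dimethyl-3,4,5,6,7,8-hexahydronaphthalen-2(1H)-ylidene]ethan-1-ol, via B-alkyl borane borinate 16 (not isolated)
Conditions: 9-BBN-H (2.3 equiv), THF, 0 °C → rt; then Pd(dppf)Cl2 (10 mol %), AsPh3, Cs2CO3, DMF/THF/H2O, 0.01 M, 50 °C
Reagents that add atoms: 9-borabicyclo[3.3.1]nonane, B1C2CCCC1CCC2 (its boron stays only in 16)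
Why: In this hydroboration and intramolecular B-alkyl Suzuki–Miyaura coupling, one equivalent of borane is consumed by the O–H, the second adds anti-Markovnikov only to the monosubstituted vinyl group, and the six-membered ring B closes on the triflate carbon with both alkene geometries retained and no stereocentre formed.

Step 8
Reactants: 17
Product: 18 (6Z)-6-(2-bromoethylidene)-1,1-dimethyl-1,2,3,4,5,6,7,8-octahydronaphthalene
Conditions: CBr4, PPh3, CH2Cl2, −20 → 0 °C
Reagents that add atoms: carbon tetrabromide, BrC(Br)(Br)Br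
Why: The Appel reaction displaces the primary allylic oxyphosphonium by SN2 under neutral conditions, so neither allylic transposition nor E/Z scrambling of the skipped diene occurs.

Step 9
Reactants: 18
Product: 19 {2-[(2Z)-5,5-dimethyl-3,4,5,6,7,8-hexahydronaphthalen-2(1H)-ylidene]ethyl}triphenylphosphonium bromide
Conditions: PPh3, MeCN, rt; precipitation with Et2O
Reagents that add atoms: triphenylphosphine, c1ccc(cc1)P(c1ccccc1)c1ccccc1
Why: SN2 quaternisation of a primary allylic bromide is fast at room temperature and leaves the alkene geometry unchanged.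

## Fragment B (dioxane)

Step 10
Reactants: 20 geraniol
Product: 21 (2S,3S)-2,3-epoxygeraniol
Conditions: Ti(OiPr)4 (5 mol %), L-(+)-diethyl tartrate (7 mol %), tBuOOH, 4 Å MS, CH2Cl2, −20 °C
Reagents that add atoms: tert-butyl hydroperoxide, CC(C)(C)OO
Why: In the Sharpless asymmetric epoxidation the titanium L-(+)-tartrate complex delivers oxygen only to the hydroxyl-bound allylic alkene, on the face that gives the (2S,3S)-epoxide in about 95 % ee, and the remote alkene is untouched.

Step 11
Reactants: 21; 22 methyl methacrylate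
Product: 23 methyl (2E)-5-[(2S,3S)-3-(hydroxymethyl)-2-methyloxiran-2-yl]-2-methylpent-2-enoate
Conditions: 22 (neat, excess, radical inhibitor), second-generation Hoveyda–Grubbs catalyst (3 mol %), 80 °C
Reagents that add atoms: none
Why: Olefin cross-metathesis exchanges the isopropylidene terminus for the methacrylate terminus, loss of a volatile alkene drives the reaction, the thermodynamically preferred (E)-enoate forms, and the epoxy alcohol stereocentres are not involved.

Step 12
Reactants: 23
Product: 24 methyl (2E,6R,7S)-6-hydroperoxy-7,8-dihydroxy-2,6-dimethyloct-2-enoate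
Conditions: H2O2 (anhydrous, Et2O, 10 equiv), H3PMo12O40 (5 mol %), 0 °C → rt
Reagents that add atoms: hydrogen peroxide, OO
Why: In this acid-catalysed perhydrolysis (borderline SN2 epoxide opening), H2O2 attacks the tertiary carbon from the back of the C–O bond so C6 is set by inversion, C7 keeps its oxygen and configuration so any leakage through an open cation gives a separable diastereomer and not the enantiomer, and the electron-poor enoate is not epoxidised.

Step 13
Reactants: 24
Product: 25 methyl (2S)-2-{(3R,6R)-6-[(1S)-1,2-dihydroxyethyl]-6-methyl-1,2-dioxan-3-yl}propanoate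
Conditions: Et2NH (0.3 equiv), CF3CH2OH, rt; chromatography, minor isomers resubmitted
Reagents that add atoms: none
Why: In this intramolecular 6-exo peroxy-Michael addition the α-effect hydroperoxide outruns both hydroxyls, C3 is set in a chair transition state with the enoate arm and the branched dihydroxyethyl group equatorial and the 6-methyl axial (arm cis to methyl), C2 is set by rapid protonation of the enolate by the solvent in its A(1,3)-minimised rotamer anti to the C3–O bond (which also suppresses epoxide formation), and only modest selectivity of about 3:1 at each centre is expected, so the isomers are separated and recycled through the reversible addition.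

Step 14
Reactants: 25
Product: 26 (2S)-2-{(3R,6R)-6-[(1S)-1,2-dihydroxyethyl]-6-methyl-1,2-dioxan-3-yl}propanoic acid
Conditions: LiOH, THF/H2O, 0 °C → rt; then 1 M HCl to pH 3
Reagents that add atoms: lithium hydroxide, [Li+].[OH-]
Why: Saponification by acyl–oxygen cleavage with cold aqueous LiOH is tolerated by the saturated dialkyl peroxide, is too weakly basic to enolise the ester (so C2 is kept), and gives a carboxylate that later protects C2 and C3 from retro-Michael opening in the basic olefination.

Step 15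
Reactants: 26
Product: 27 (2S)-2-[(3R,6R)-6-formyl-6-methyl-1,2-dioxan-3-yl]propanoic acid
Conditions: NaIO4, THF/H2O, 0 °C
Reagents that add atoms: none
Why: The Malaprade glycol cleavage is neutral and leaves the O–O bond alone, and the aldehyde it unveils sits on a quaternary carbon and so cannot epimerise or enolise.

## Union and end game

Step 16
Reactants: 19; 27
Product: 30 (2S)-2-[(3R,6R)-6-{(3Z)-3-[5,5-dimethyl-3,4,5,6,7,8-hexahydronaphthalen-2(1H)-ylidene]prop-1-en-1-yl}-6-methyl-1,2-dioxan-3-yl]propanoic acid (E/Z mixture at the new C=C), via allylic ylide 28 (not isolated), via sodium carboxylate 29 (not isolated)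
Conditions: 19, NaN(SiMe3)2, THF, −78 → 0 °C; separately 27, NaN(SiMe3)2 (1.0 equiv), THF, −78 °C; combine, −78 °C → rt; 1 M HCl to pH 4
Reagents that add atoms: sodium bis(trimethylsilyl)amide, [Na+].C[Si](C)(C)[N-][Si](C)(C)C (its sodium stays only in 29)
Why: In this Wittig olefination the semi-stabilised allylic ylide adds to the non-enolisable aldehyde faster than it attacks the hindered dialkyl peroxide, the trisubstituted alkene of the ylide keeps its geometry, the geometry of the new disubstituted alkene is irrelevant, and no stereocentre is touched.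

Step 17
Reactants: 30
Product: 31 (2S)-2-[(3R,6S)-6-{(3Z)-3-[5,5-dimethyl-3,4,5,6,7,8-hexahydronaphthalen-2(1H)-ylidene]propyl}-6-methyl-1,2-dioxan-3-yl]propanoic acid (target)
Conditions: KO2CN=NCO2K, AcOH, MeOH/CH2Cl2, 0 °C → rt, added in portions and monitored
Reagents that add atoms: none
Why: Diimide reduction transfers H2 in a concerted way to the 1,2-disubstituted C=C about ten times faster than to the tri- and tetrasubstituted alkenes and does not cleave O–O bonds, and the C6 descriptor changes from R to S only because the CIP ranking changes.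

## Compound list

1 | 2,2-dimethylcyclohexanone | CC1(C)CCCCC1=O | starting material
2 | 3-bromo-1-(trimethylsilyl)prop-1-yne | C[Si](C)(C)C#CCBr | starting material
3 | lithium enolate of 1 | [Li+].[O-]C1=CCCCC1(C)C | intermediate (not isolated)
4 | 2,2-dimethyl-6-[3-(trimethylsilyl)prop-2-yn-1-yl]cyclohexan-1-one (racemic) | C[Si](C)(C)C#CCC1CCCC(C)(C)C1=O | intermediate
5 | potassium enolate of 4 | [K+].[O-]C1=C(CC#C[Si](C)(C)C)CCCC1(C)C | intermediate (not isolated)
6 | 6,6-dimethyl-2-[3-(trimethylsilyl)prop-2-yn-1-yl]cyclohex-1-en-1-yl triflate | C[Si](C)(C)C#CCC1=C(OS(=O)(=O)C(F)(F)F)C(C)(C)CCC1 | intermediate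
7 | 6,6-dimethyl-2-(prop-2-yn-1-yl)cyclohex-1-en-1-yl triflate | C#CCC1=C(OS(=O)(=O)C(F)(F)F)C(C)(C)CCC1 | intermediate
8 | methyl chloroformate | COC(=O)Cl | starting material
9 | lithium acetylide of 7 | [Li+].[C-]#CCC1=C(OS(=O)(=O)C(F)(F)F)C(C)(C)CCC1 | intermediate (not isolated)
10 | methyl 4-{3,3-dimethyl-2-[(trifluoromethylsulfonyl)oxy]cyclohex-1-en-1-yl}but-2-ynoate | COC(=O)C#CCC1=C(OS(=O)(=O)C(F)(F)F)C(C)(C)CCC1 | intermediate
11 | vinylmagnesium bromide | C=C[Mg]Br | starting material
12 | vinylcopper | C=C[Cu] | intermediate (not isolated)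
13 | alkenylcopper syn-adduct of 10 | COC(=O)/C([Cu])=C(/C=C)CC1=C(OS(=O)(=O)C(F)(F)F)C(C)(C)CCC1 | intermediate (not isolated)
14 | methyl (2E)-3-({3,3-dimethyl-2-[(trifluoromethylsulfonyl)oxy]cyclohex-1-en-1-yl}methyl)penta-2,4-dienoate | COC(=O)/C=C(/C=C)CC1=C(OS(=O)(=O)C(F)(F)F)C(C)(C)CCC1 | intermediate
15 | 2-[(2E)-2-ethenyl-4-hydroxybut-2-en-1-yl]-6,6-dimethylcyclohex-1-en-1-yl triflate | OC/C=C(/C=C)CC1=C(OS(=O)(=O)C(F)(F)F)C(C)(C)CCC1 | intermediate
16 | B-alkyl-9-BBN and O-borinate derivative of 15 | B1(OC/C=C(/CCB2C3CCCC2CCC3)CC2=C(OS(=O)(=O)C(F)(F)F)C(C)(C)CCC2)C2CCCC1CCC2 | intermediate (not isolated)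
17 | 2-[(2Z)-5,5-dimethyl-3,4,5,6,7,8-hexahydronaphthalen-2(1H)-ylidene]ethan-1-ol | OC/C=C1/CCC2=C(CCCC2(C)C)C1 | intermediate
18 | (6Z)-6-(2-bromoethylidene)-1,1-dimethyl-1,2,3,4,5,6,7,8-octahydronaphthalene | BrC/C=C1/CCC2=C(CCCC2(C)C)C1 | intermediate
19 | {2-[(2Z)-5,5-dimethyl-3,4,5,6,7,8-hexahydronaphthalen-2(1H)-ylidene]ethyl}triphenylphosphonium bromide | [Br-].C(/C=C1/CCC2=C(CCCC2(C)C)C1)[P+](c1ccccc1)(c1ccccc1)c1ccccc1 | intermediate
20 | geraniol | CC(C)=CCC/C(C)=C/CO | starting material
21 | (2S,3S)-2,3-epoxygeraniol | CC(C)=CCC[C@]1(C)O[C@H]1CO | intermediate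
22 | methyl methacrylate | C=C(C)C(=O)OC | starting material
23 | methyl (2E)-5-[(2S,3S)-3-(hydroxymethyl)-2-methyloxiran-2-yl]-2-methylpent-2-enoate | COC(=O)/C(C)=C/CC[C@]1(C)O[C@H]1CO | intermediate
24 | methyl (2E,6R,7S)-6-hydroperoxy-7,8-dihydroxy-2,6-dimethyloct-2-enoate | COC(=O)/C(C)=C/CC[C@@](C)(OO)[C@@H](O)CO | intermediate
25 | methyl (2S)-2-{(3R,6R)-6-[(1S)-1,2-dihydroxyethyl]-6-methyl-1,2-dioxan-3-yl}propanoate | C[C@H](C(=O)OC)[C@H]1CC[C@](C)([C@@H](O)CO)OO1 | intermediate
26 | (2S)-2-{(3R,6R)-6-[(1S)-1,2-dihydroxyethyl]-6-methyl-1,2-dioxan-3-yl}propanoic acid | C[C@H](C(=O)O)[C@H]1CC[C@](C)([C@@H](O)CO)OO1 | intermediate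
27 | (2S)-2-[(3R,6R)-6-formyl-6-methyl-1,2-dioxan-3-yl]propanoic acid | C[C@H](C(=O)O)[C@H]1CC[C@](C)(C=O)OO1 | intermediate
28 | allylic ylide from 19 | [CH-](/C=C1/CCC2=C(CCCC2(C)C)C1)[P+](c1ccccc1)(c1ccccc1)c1ccccc1 | intermediate (not isolated)
29 | sodium carboxylate of 27 | [Na+].C[C@H](C(=O)[O-])[C@H]1CC[C@](C)(C=O)OO1 | intermediate (not isolated)
30 | (2S)-2-[(3R,6R)-6-{(3Z)-3-[5,5-dimethyl-3,4,5,6,7,8-hexahydronaphthalen-2(1H)-ylidene]prop-1-en-1-yl}-6-methyl-1,2-dioxan-3-yl]propanoic acid (E/Z at C1'=C2') | C[C@H](C(=O)O)[C@H]1CC[C@](C)(C=C/C=C2/CCC3=C(CCCC3(C)C)C2)OO1 | intermediate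
31 | (2S)-2-[(3R,6S)-6-{(3Z)-3-[5,5-dimethyl-3,4,5,6,7,8-hexahydronaphthalen-2(1H)-ylidene]propyl}-6-methyl-1,2-dioxan-3-yl]propanoic acid | C[C@H](C(=O)O)[C@H]1CC[C@](C)(CC/C=C2/CCC3=C(CCCC3(C)C)C2)OO1 | target

## Step count and longest linear sequence

- Total step count: 17.
- Longest linear sequence: 11 (steps 1–9, 16, 17), which is 11/17 = 0.65 of the total.

## Three steps most likely to fail

**Step 13 (peroxy-Michael closure).** The risks are slow addition to the α-methyl enoate, base-induced cleavage of the free β-hydroxy hydroperoxide, and weak control of C3 relative to C6. The fallback steers the closure with protecting groups; it sets out from 24 and comes back at 25. Exhaustive silylation (tBuMe2SiOTf, 2,6-lutidine, CH2Cl2, −78 → 0 °C) gives methyl (2E,6R,7S)-7,8-bis[(tert-butyldimethylsilyl)oxy]-6-[(tert-butyldimethylsilyl)peroxy]-2,6-dimethyloct-2-enoate F1. One equivalent of Bu4NF in THF/CF3CH2OH at −20 °C cleaves only the labile O–O–Si bond. The free peroxy anion then closes onto the enoate with no free hydroxyl present and with a much bulkier group on C6 that must sit equatorial. This gives methyl (2S)-2-{(3R,6R)-6-[(1S)-1,2-bis[(tert-butyldimethylsilyl)oxy]ethyl]-6-methyl-1,2-dioxan-3-yl}propanoate F2. HF·pyridine in THF then returns 25.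

**Step 12 (perhydrolysis).** The risks are partial loss of configuration at the tertiary carbon and a low yield. The fallback replaces ionic opening by radical peroxidation and separation of epimers; it sets out from 23 and comes back at 24. Epoxide-to-allylic-ether isomerisation (Me3SiOTf, 2,6-lutidine, then DBU) gives methyl (2E,7R)-2-methyl-6-methylidene-7,8-bis[(trimethylsilyl)oxy]oct-2-enoate F3. Cobalt-catalysed hydroperoxysilylation of the 1,1-disubstituted alkene (Co(thd)2, thd = 2,2,6,6-tetramethylheptane-3,5-dionate, O2, Et3SiH, ClCH2CH2Cl, rt) leaves the enoate alone. It gives methyl (2E,6R,7S)-2,6-dimethyl-6-[(triethylsilyl)peroxy]-7,8-bis[(trimethylsilyl)oxy]oct-2-enoate F4 together with its C6 epimer methyl (2E,6S,7S)-2,6-dimethyl-6-[(triethylsilyl)peroxy]-7,8-bis[(trimethylsilyl)oxy]oct-2-enoate F5. The two are diastereomers because C7 is fixed, so they are separated on silica. HF·pyridine converts F4 into 24.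

**Step 7 (closure of ring B on a neopentyl, tetrasubstituted triflate).** The risks are slow oxidative addition, β-hydride elimination and reduction of the triflate. The fallback closes the ring at the other bond by an intramolecular conjugate addition; it sets out from 10 and comes back at 17. Intermolecular Stille vinylation of the triflate (Bu3SnCH=CH2, Pd(PPh3)4, LiCl, THF, 60 °C) gives methyl 4-(2-ethenyl-3,3-dimethylcyclohex-1-en-1-yl)but-2-ynoate F6. 9-BBN-H adds to the terminal CH2 of the twisted vinyl group to give methyl 4-{2-[2-(9-borabicyclo[3.3.1]nonan-9-yl)ethyl]-3,3-dimethylcyclohex-1-en-1-yl}but-2-ynoate F7. Copper-catalysed syn conjugate addition of the alkylborane to the tethered ynoate (CuOAc, P(OPh)3, KOtBu cat., tBuOH, dioxane, 40 °C) puts the new ring carbon and the proton on the same side. This leads to methyl (2Z)-2-[5,5-dimethyl-3,4,5,6,7,8-hexahydronaphthalen-2(1H)-ylidene]acetate F8 with the same alkene geometry as the main route. iBu2AlH then gives 17.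

## Further compounds

F1 | step 13 | methyl (2E,6R,7S)-7,8-bis[(tert-butyldimethylsilyl)oxy]-6-[(tert-butyldimethylsilyl)peroxy]-2,6-dimethyloct-2-enoate | COC(=O)/C(C)=C/CC[C@@](C)(OO[Si](C)(C)C(C)(C)C)[C@@H](O[Si](C)(C)C(C)(C)C)CO[Si](C)(C)C(C)(C)C
F2 | step 13 | methyl (2S)-2-{(3R,6R)-6-[(1S)-1,2-bis[(tert-butyldimethylsilyl)oxy]ethyl]-6-methyl-1,2-dioxan-3-yl}propanoate | C[C@H](C(=O)OC)[C@H]1CC[C@](C)([C@@H](O[Si](C)(C)C(C)(C)C)CO[Si](C)(C)C(C)(C)C)OO1
F3 | step 12 | methyl (2E,7R)-2-methyl-6-methylidene-7,8-bis[(trimethylsilyl)oxy]oct-2-enoate | COC(=O)/C(C)=C/CCC(=C)[C@@H](O[Si](C)(C)C)CO[Si](C)(C)C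
F4 | step 12 | methyl (2E,6R,7S)-2,6-dimethyl-6-[(triethylsilyl)peroxy]-7,8-bis[(trimethylsilyl)oxy]oct-2-enoate | COC(=O)/C(C)=C/CC[C@@](C)(OO[Si](CC)(CC)CC)[C@@H](O[Si](C)(C)C)CO[Si](C)(C)C
F5 | step 12 | methyl (2E,6S,7S)-2,6-dimethyl-6-[(triethylsilyl)peroxy]-7,8-bis[(trimethylsilyl)oxy]oct-2-enoate | COC(=O)/C(C)=C/CC[C@](C)(OO[Si](CC)(CC)CC)[C@@H](O[Si](C)(C)C)CO[Si](C)(C)C
F6 | step 7 | methyl 4-(2-ethenyl-3,3-dimethylcyclohex-1-en-1-yl)but-2-ynoate | COC(=O)C#CCC1=C(C=C)C(C)(C)CCC1
F7 | step 7 | methyl 4-{2-[2-(9-borabicyclo[3.3.1]nonan-9-yl)ethyl]-3,3-dimethylcyclohex-1-en-1-yl}but-2-ynoate | COC(=O)C#CCC1=C(CCB2C3CCCC2CCC3)C(C)(C)CCC1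
F8 | step 7 | methyl (2Z)-2-[5,5-dimethyl-3,4,5,6,7,8-hexahydronaphthalen-2(1H)-ylidene]acetate | COC(=O)/C=C1/CCC2=C(CCCC2(C)C)C1
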